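## The problem

Compound 17 is a diaryl ether whose bridging oxygen is flanked by three ortho substituents: the C2 hydroxyl and the C6 pentyl group on ring A, and the carboxyl group on ring B. Ring A is electron-rich and doubly ortho-substituted at the ether carbon, so joining two finished rings by aryl–oxygen coupling is the least attractive way to make this bond. Ring B carries the carboxyl group between the aryloxy oxygen and a pentanoyl group. This 2-acylbenzoic acid equilibrates with its lactol, and as an ester under alkoxide it would condense to an indane-1,3-dione, so it has to travel in masked form. The target has no stereocentre; the two stereocentres that appear on the way (a phthalide carbinol carbon and one quaternary ring carbon) control nothing and are erased. The sensitive elements are three: ring A, a hydroxyquinol monoaryl ether that is easily oxidised as the free phenol or phenoxide; the C2 hydroxyl and the carboxyl group, which can close to a seven-membered depsidone lactone under dehydrating conditions; and the two free hydroxyls of ring A, which must stay distinct from the single methyl ether of ring B. The enabling feature is that ring A is olivetol with the ether oxygen on C1, the carbon between the C2 hydroxyl and the pentyl-bearing C6. In a malonate–ynone resorcinol synthesis this carbon is the malonate carbon, so ring A can be grown on an oxygen already attached to ring B, and the ether bond becomes an alkylation at sp3 carbon.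

## Retrosynthesis

**Protecting groups and oxidation level (17 ⇒ 16 ⇒ 14).** The two aryl–O–CH2OMe bonds of 16 are the last to be cut. Keto acid 16 is traced to phthalide 14 by re-forming the lactone C–O bond and lowering the ketone to the carbinol; in the forward sense hydroxide opens the lactone to carboxylate 15, whose carbinol is then oxidised. A phthalide is preferred to a keto ester because it has no enolisable ketone and cannot form an indanedione under the alkoxide of the key step. The acetals are needed only because free ring A would not survive an alkaline oxidation. The forward steps must oxidise one secondary benzylic alkoxide without touching two electron-rich rings, and must remove the acetals without dehydrating the keto acid.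

**Aromatic ring A from a blocked dione (14 ⇒ 13 ⇒ 11).** Resorcinol 13 is the free-phenol form of 14. It is traced to cyclohexenedione 11 by re-attaching a methoxycarbonyl group to C1 (through acid 12). This gives no simplification in size, but it exposes the 1,3-dicarbonyl pattern that the key step makes. Removing the ester forward is driven by aromatisation, and it delivers both hydroxyls of ring A free while the ring B methyl ether is untouched, so the oxygens never need to be differentiated.

**Key disconnection (11 ⇒ 8 + 9).** Bonds C1–C6 and C2–C3 of ring A are cut. C1 becomes the carbanion carbon of aryloxymalonate 8, C6 the β-carbon of non-3-yn-2-one 9, C3 the methyl carbon of 9 and C2 an ester carbonyl of 8; the open-chain adduct is 10. The neighbouring cut, the aryl–oxygen bond itself, would require coupling of two hindered, electron-rich partners. Other two-bond cuts of ring A would not place the oxygen-bearing carbon at a nucleophilic position. The precursors are a purchased nine-carbon ynone and a malonate with ring B complete. The forward reaction asks a tertiary carbanion to add to a β-alkyl ynone and the resulting enone to close by Claisen condensation.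

**Ether bond (8 ⇒ 6 + 7).** The O–C(sp3) bond between the phenol oxygen of 6 and the malonate carbon is cut, giving hydroxyphthalide 6 and dimethyl bromomalonate 7. An SN2 displacement by phenoxide is indifferent to the ortho crowding that would slow any aryl–oxygen coupling. The forward step must stop at mono-alkylation.

**Ring B (6 ⇒ 5 ⇒ 3 ⇒ 2 ⇒ 1).** The free hydroxyl of 6 comes from the methyl ether of 5 next to the lactone carbonyl (O–CH3 cut, directed by chelation). The lactone of 5 is cut at the aryl–carboxyl bond (through hydroxy acid 4), giving bromo alcohol 3. The C–Br bond of 3 comes from bromination of carbinol 2, and the butyl–carbinol bond of 2 from Grignard addition to 3,5-dimethoxybenzaldehyde 1. Each step is a standard aromatic operation with regiochemistry set by the 3,5-dioxygenation.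

## Roads not taken

**Alternative 1: Alder–Rickert construction of ring B.** The cut goes through two bonds of ring B, on either side of the ester and side-chain carbons. Forward, the aryloxy silyloxy diene A3 (made from phenol A2 and a cyclic 1,3-dione) would be heated with ynoate A4; the bicyclo[2.2.2]octadiene adduct loses its two-carbon bridge by cycloreversion and gives benzoate A1.
- Merits: the ether oxygen is installed by addition–elimination at a vinylogous acyl carbon, not by aryl coupling; the polarised diene fixes the substitution pattern of ring B; and the reaction class is thermal, metal-free and well established for 1,3-dioxygenated dienes with propiolates. In precedent for the key event this road is stronger than the chosen one.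
- Weak points: A2 is a tri-oxygenated phenol that is not an article of commerce and needs its own multi-step preparation. The cycloaddition needs high temperature with a γ-branched ynoate. A1 still requires exchange of the aryl silyl ether for a methyl ether, hydrolysis of a doubly ortho-substituted ester, oxidation of the carbinol, and debenzylation in the presence of an aryl ketone.
- Comparison: the chosen plan builds ring A with its oxygen pattern unprotected and already attached to a ring B that comes in four steps from aldehyde 1, with no separate synthesis of a ring A phenol and fewer protecting-group exchanges.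

**Alternative 2: ruthenium [2+2+2] cyclotrimerisation.** Three bonds of ring B are cut. Forward, diyne ester A6 and methoxyacetylene A7 would be cyclotrimerised on Cp*RuCl(cod) to give phthalide A5, closing ring B and the lactone in one step.
- Merits: it is the most convergent of the four plans. A5 is the bis-benzyl counterpart of 14, so it would arrive directly at the stage the chosen route reaches after step 8, and ring A never appears as a free phenol.
- Weak points: A6 is a push–pull aryl ynol ether that is prone to hydration, and making it again requires A2 plus several steps of ynol ether chemistry. A7 is volatile and unstable. The position of the methoxy group (meta, not ortho, to the aryloxy group) depends on catalyst control that is not established when both partners are oxygen-substituted alkynes. Ester-tethered diynes also cyclise reluctantly.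
- Comparison: if the cyclotrimerisation worked, this road would be shorter from its fragments. The chosen plan offers bench-stable intermediates and a regiochemistry fixed by connectivity, not by a catalyst.

**Alternative 3: Catellani three-component assembly.** The cut removes the ring B–acyl bond and the ring B–alkenyl bond. Forward, aryl iodide A9, pentanoic anhydride A10 and tert-butyl acrylate A11 would be combined under Pd(OAc)2 (divalent palladium) with a strained bicyclic alkene as transient mediator, giving A8 by ortho acylation followed by ipso Heck coupling; no ring is closed.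
- Merits: it is modular and catalytic, and the ketone is installed at its final oxidation level, so no late carbinol oxidation is needed. In that respect it is better than the chosen plan.
- Weak points: A9 is already the hindered diaryl ether, so the hardest bond is left to a conventional coupling of A2 with a halogenated anisole. The carboxyl carbon arrives as a three-carbon acrylate that must be degraded by oxidative cleavage in the presence of two electron-rich rings. Debenzylation again meets an aryl ketone.
- Comparison: the chosen plan has a late oxidation (step 9) that this road avoids, but it makes the ether by SN2 and needs no oxidative cleavage.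

Key step: step 6

Assumption: non-3-yn-2-one (9) is taken as a purchasable reagent, and 17 is drawn as the open keto acid although it will equilibrate with its ring-closed lactol tautomer.

## Route

Step 1
Reactants: 1 3,5-dimethoxybenzaldehyde
Product: 2 1-(3,5-dimethoxyphenyl)pentan-1-ol (racemic)
Conditions: BuMgBr, THF, 0 °C to rt; aq NH4Cl
Reagents that add atoms: butylmagnesium bromide, CCCC[Mg]Br
Why: Grignard addition to an aromatic aldehyde; the new carbinol centre needs no control because it is oxidised to the ketone in step 9.

Step 2
Reactants: 2 1-(3,5-dimethoxyphenyl)pentan-1-ol (racemic)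
Product: 3 1-(2-bromo-3,5-dimethoxyphenyl)pentan-1-ol (racemic)
Conditions: NBS, MeCN, 0 °C to rt
Reagents that add atoms: N-bromosuccinimide, O=C1CCC(=O)N1Br
Why: Electrophilic aromatic bromination; the position ortho to the side chain is para to one methoxy group and ortho to the other and is less hindered than the position between both methoxy groups, as is general for 3,5-dimethoxybenzyl alcohols.

Step 3
Reactants: 3 1-(2-bromo-3,5-dimethoxyphenyl)pentan-1-ol (racemic)
Product: 5 3-butyl-5,7-dimethoxyisobenzofuran-1(3H)-one (racemic), via hydroxy acid 4 (not isolated)
Conditions: n-BuLi (2.2 equiv), THF, −78 °C; CO2; then 2 M HCl, rt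
Reagents that add atoms: carbon dioxide, O=C=O
Why: Deprotonation of the alcohol and bromine–lithium exchange give an aryllithium that is carboxylated; on acidification hydroxy acid 4 closes spontaneously to the five-membered lactone (phthalide formation).

Step 4
Reactants: 5 3-butyl-5,7-dimethoxyisobenzofuran-1(3H)-one (racemic)
Product: 6 3-butyl-7-hydroxy-5-methoxyisobenzofuran-1(3H)-one (racemic)
Conditions: BCl3, CH2Cl2, −78 to 0 °C; H2O
Reagents that add atoms: none
Why: Chelation-directed aryl methyl ether cleavage; BCl3 binds the lactone carbonyl and cleaves only the methoxy group beside it, leaving the C5 methyl ether that the target keeps.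

Step 5
Reactants: 6 3-butyl-7-hydroxy-5-methoxyisobenzofuran-1(3H)-one (racemic); 7 dimethyl bromomalonate
Product: 8 dimethyl 2-[(3-butyl-5-methoxy-1-oxo-1,3-dihydroisobenzofuran-7-yl)oxy]malonate (racemic)
Conditions: K2CO3, acetone, 56 °C
Reagents that add atoms: none
Why: Williamson-type SN2 O-alkylation of a phenoxide by an α-halo malonate; displacement at sp3 carbon is insensitive to the crowding around the phenol oxygen, and the bromide is kept near one equivalent so that the acidic product is not alkylated again.

Step 6
Reactants: 8 dimethyl 2-[(3-butyl-5-methoxy-1-oxo-1,3-dihydroisobenzofuran-7-yl)oxy]malonate (racemic); 9 non-3-yn-2-one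
Product: 11 methyl 1-[(3-butyl-5-methoxy-1-oxo-1,3-dihydroisobenzofuran-7-yl)oxy]-2,4-dioxo-6-pentylcyclohex-5-ene-1-carboxylate (mixture of diastereomers), via Michael adduct 10 (not isolated)
Conditions: NaOMe (1.5 equiv), MeOH–THF, 0 to 60 °C; then 1 M HCl
Reagents that add atoms: none
Why: Proposed new method: NaOMe converts 8 into its tertiary, ester- and oxygen-stabilised carbanion, which adds to the pentyl-bearing β-carbon of ynone 9 (bond C1–C6 of ring A) and gives enone 10 after protonation; the closest known reaction type is the Michael–Claisen annulation of unsubstituted malonates with alk-3-yn-2-ones that delivers resorcylates, and the new element is a 2-aryloxymalonate as donor, which stops the sequence at a blocked dione. The E and Z isomers of 10 should interconvert under methoxide through the extended dienolate formed by deprotonation of the pentyl CH2 next to the double bond, so the Z isomer (acetyl cis to the malonate carbon) is continuously supplied. Its methyl-ketone enolate attacks one malonate ester in a 6-(enolendo)-exo-trig Claisen closure (bond C2–C3), a mode favoured for enolates, and this closes the carbocycle that becomes ring A. Loss of methoxide gives 11, which is deprotonated at C3 to a vinylogous-acid enolate, and this last acid–base step pulls the preceding equilibria forward. Regiochemistry needs no control, because the malonate carbon is the only donor and the β-carbon of 9 the only acceptor site, so the aryloxy carbon ends between the ester-derived carbonyl (the future C2 hydroxyl) and the pentyl-bearing carbon. Chemoselectivity rests on reversibility: attack of the carbanion on the neighbouring lactone carbonyl would give a non-enolisable β-keto diester that methoxide cleaves again, and any methanolysis of the lactone is undone on acidification. The new quaternary centre forms without control beside the racemic phthalide carbon, which is acceptable because both centres are removed in steps 7 and 9.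

Step 7
Reactants: 11 methyl 1-[(3-butyl-5-methoxy-1-oxo-1,3-dihydroisobenzofuran-7-yl)oxy]-2,4-dioxo-6-pentylcyclohex-5-ene-1-carboxylate (mixture of diastereomers)
Product: 13 3-butyl-7-(2,4-dihydroxy-6-pentylphenoxy)-5-methoxyisobenzofuran-1(3H)-one (racemic), via dione carboxylic acid 12 (not isolated)
Conditions: LiCl, DMSO–H2O, 140 °C; dilute HCl work-up
Reagents that add atoms: none
Why: Krapcho dealkoxycarbonylation; chloride demethylates the ester by SN2, the β-keto carboxylate of 12 loses CO2, and the resulting dienolate is the phenoxide of the resorcinol, so aromatisation drives the step and both ring A hydroxyls appear free beside the intact ring B methyl ether.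

Step 8
Reactants: 13 3-butyl-7-(2,4-dihydroxy-6-pentylphenoxy)-5-methoxyisobenzofuran-1(3H)-one (racemic)
Product: 14 7-[2,4-bis(methoxymethoxy)-6-pentylphenoxy]-3-butyl-5-methoxyisobenzofuran-1(3H)-one (racemic)
Conditions: MOMCl, i-Pr2NEt, CH2Cl2, 0 °C to rt
Reagents that add atoms: chloromethyl methyl ether, COCCl
Why: Standard protection of phenols as methoxymethyl ethers; it is needed because the free hydroxyquinol-type ring would not survive the alkaline oxidation of step 9.

Step 9
Reactants: 14 7-[2,4-bis(methoxymethoxy)-6-pentylphenoxy]-3-butyl-5-methoxyisobenzofuran-1(3H)-one (racemic)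
Product: 16 2-[2,4-bis(methoxymethoxy)-6-pentylphenoxy]-4-methoxy-6-pentanoylbenzoic acid, via sodium hydroxy carboxylate 15 (not isolated)
Conditions: NaOH, H2O–t-BuOH, 80 °C; then KMnO4 (0.7 equiv), 0 °C; filter; cold 1 M HCl to pH 3
Reagents that add atoms: sodium hydroxide, [Na+].[OH-]
Why: Lactone saponification followed by permanganate oxidation of the secondary benzylic alkoxide in cold alkali, the classical conversion of 3-alkylphthalides into 2-acylbenzoic acids; once the carbinol is a ketone the phthalide cannot re-form, and aryl ethers and acetals are inert to base and to cold permanganate.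

Step 10
Reactants: 16 2-[2,4-bis(methoxymethoxy)-6-pentylphenoxy]-4-methoxy-6-pentanoylbenzoic acid
Product: 17 2-(2,4-dihydroxy-6-pentylphenoxy)-4-methoxy-6-pentanoylbenzoic acid
Conditions: 3 M HCl (aq), THF, 45 °C, dilute
Reagents that add atoms: none
Why: Acid-catalysed hydrolysis of the two methoxymethyl acetals; the aqueous medium keeps the product as the keto acid or its lactol and avoids both the pseudo-ester that an alcohol solvent would give and dehydrative ring closure.

## Compound list

1 | 3,5-dimethoxybenzaldehyde | COc1cc(C=O)cc(OC)c1 | starting material
2 | 1-(3,5-dimethoxyphenyl)pentan-1-ol (racemic) | CCCCC(O)c1cc(OC)cc(OC)c1 | intermediate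
3 | 1-(2-bromo-3,5-dimethoxyphenyl)pentan-1-ol (racemic) | CCCCC(O)c1cc(OC)cc(OC)c1Br | intermediate
4 | 2-(1-hydroxypentyl)-4,6-dimethoxybenzoic acid (racemic) | CCCCC(O)c1cc(OC)cc(OC)c1C(=O)O | intermediate (not isolated)
5 | 3-butyl-5,7-dimethoxyisobenzofuran-1(3H)-one (racemic) | CCCCC1OC(=O)c2c(OC)cc(OC)cc12 | intermediate
6 | 3-butyl-7-hydroxy-5-methoxyisobenzofuran-1(3H)-one (racemic) | CCCCC1OC(=O)c2c(O)cc(OC)cc12 | intermediate
7 | dimethyl bromomalonate | COC(=O)C(Br)C(=O)OC | starting material
8 | dimethyl 2-[(3-butyl-5-methoxy-1-oxo-1,3-dihydroisobenzofuran-7-yl)oxy]malonate (racemic) | COC(=O)C(Oc1cc(OC)cc2c1C(=O)OC2CCCC)C(=O)OC | intermediate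
9 | non-3-yn-2-one | CCCCCC#CC(C)=O | starting material
10 | dimethyl 2-[(3-butyl-5-methoxy-1-oxo-1,3-dihydroisobenzofuran-7-yl)oxy]-2-[(Z)-2-oxonon-3-en-4-yl]malonate (racemic; the Z isomer is the one that closes) | CCCCC/C(=C/C(C)=O)C(Oc1cc(OC)cc2c1C(=O)OC2CCCC)(C(=O)OC)C(=O)OC | intermediate (not isolated)
11 | methyl 1-[(3-butyl-5-methoxy-1-oxo-1,3-dihydroisobenzofuran-7-yl)oxy]-2,4-dioxo-6-pentylcyclohex-5-ene-1-carboxylate (mixture of diastereomers) | CCCCCC1=CC(=O)CC(=O)C1(Oc1cc(OC)cc2c1C(=O)OC2CCCC)C(=O)OC | intermediate
12 | 1-[(3-butyl-5-methoxy-1-oxo-1,3-dihydroisobenzofuran-7-yl)oxy]-2,4-dioxo-6-pentylcyclohex-5-ene-1-carboxylic acid (mixture of diastereomers) | CCCCCC1=CC(=O)CC(=O)C1(Oc1cc(OC)cc2c1C(=O)OC2CCCC)C(=O)O | intermediate (not isolated)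
13 | 3-butyl-7-(2,4-dihydroxy-6-pentylphenoxy)-5-methoxyisobenzofuran-1(3H)-one (racemic) | CCCCCc1cc(O)cc(O)c1Oc1cc(OC)cc2c1C(=O)OC2CCCC | intermediate
14 | 7-[2,4-bis(methoxymethoxy)-6-pentylphenoxy]-3-butyl-5-methoxyisobenzofuran-1(3H)-one (racemic) | CCCCCc1cc(OCOC)cc(OCOC)c1Oc1cc(OC)cc2c1C(=O)OC2CCCC | intermediate
15 | sodium 2-[2,4-bis(methoxymethoxy)-6-pentylphenoxy]-6-(1-hydroxypentyl)-4-methoxybenzoate (racemic) | CCCCCc1cc(OCOC)cc(OCOC)c1Oc1cc(OC)cc(C(O)CCCC)c1C(=O)[O-].[Na+] | intermediate (not isolated)
16 | 2-[2,4-bis(methoxymethoxy)-6-pentylphenoxy]-4-methoxy-6-pentanoylbenzoic acid | CCCCCc1cc(OCOC)cc(OCOC)c1Oc1cc(OC)cc(C(=O)CCCC)c1C(=O)O | intermediate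
17 | 2-(2,4-dihydroxy-6-pentylphenoxy)-4-methoxy-6-pentanoylbenzoic acid | CCCCCc1cc(O)cc(O)c1Oc1cc(OC)cc(C(=O)CCCC)c1C(=O)O | target

## Step count and risk

Total: 10 steps. Longest linear sequence: 10 steps from 1; compounds 7 and 9 are purchased and enter at steps 5 and 6.

**Step 6 (key step, proposed new method).** The most likely failure is stalling at the open-chain adduct because the alkene geometry holds the ketone away from the esters. The second is consumption of the ynone by methoxide addition or base-induced isomerisation and oligomerisation before the hindered carbanion has added. The fallback uses known chemistry and sets out from 8. Commercial (E)-non-3-en-2-one replaces 9 under the same base. The Michael–Claisen annulation of malonates with enones is the established route to 5-alkylcyclohexane-1,3-diones; it has no geometric constraint and should give methyl 1-[(3-butyl-5-methoxy-1-oxo-1,3-dihydroisobenzofuran-7-yl)oxy]-2,4-dioxo-6-pentylcyclohexane-1-carboxylate F1. LiCl in wet DMSO would then remove the ester to give 3-butyl-7-[(2,4-dioxo-6-pentylcyclohexyl)oxy]-5-methoxyisobenzofuran-1(3H)-one F2. Bromination between the carbonyls (Br2, DMF, 0 °C) and thermal loss of HBr, the classical aromatisation used for olivetol, would then give 13, where the fallback rejoins the route.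

**Step 9.** The risk is over-oxidation (attack of permanganate on the benzylic methylene of the pentyl chain or on the electron-rich rings), or incomplete oxidation followed by relactonisation on acidification, which would return 14. The fallback sets out from 14 and moves the oxidation into a neutral organic medium. After saponification with NaOH (1.05 equiv) and evaporation, the carboxylate is alkylated with iodomethane in DMF to give methyl 2-[2,4-bis(methoxymethoxy)-6-pentylphenoxy]-6-(1-hydroxypentyl)-4-methoxybenzoate F3. Dess–Martin periodinane in CH2Cl2 oxidises the carbinol to methyl 2-[2,4-bis(methoxymethoxy)-6-pentylphenoxy]-4-methoxy-6-pentanoylbenzoate F4. LiOH in aqueous THF, assisted by the neighbouring ketone, then hydrolyses the ester and rejoins the route at 16.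

**Step 5.** The risk is halogen transfer from the bromomalonate to the electron-rich phenoxide (ring bromination with reduction of the reagent), and further reaction of the acidic product with bromomalonate under the carbonate base. The fallback sets out from 6 and forms the same O–C bond without base. Insertion of the carbenoid from dimethyl diazomalonate into the phenol O–H bond, catalysed by Rh2(OAc)4 (divalent rhodium) in toluene at 80 °C, gives 8 directly, where the route continues.

**Step 10.** The risk is re-alkylation of the liberated, highly nucleophilic resorcinol ring by the formaldehyde set free during acetal cleavage, or dehydrative closure of the keto acid if the acid is too strong. The fallback sets out from 13 and replaces the acetals by benzyl ethers, which are removed under neutral conditions. BnBr and K2CO3 in DMF give 7-[2,4-bis(benzyloxy)-6-pentylphenoxy]-3-butyl-5-methoxyisobenzofuran-1(3H)-one F5 (identical in structure with A5). The saponification–permanganate sequence of step 9 gives 2-[2,4-bis(benzyloxy)-6-pentylphenoxy]-4-methoxy-6-pentanoylbenzoic acid F6. Hydrogenolysis (H2, Pd/C, EtOAc), stopped once the benzyl groups are gone so that the aryl ketone is spared, arrives at 17.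

## Further compounds

F1 | step 6 | methyl 1-[(3-butyl-5-methoxy-1-oxo-1,3-dihydroisobenzofuran-7-yl)oxy]-2,4-dioxo-6-pentylcyclohexane-1-carboxylate (mixture of diastereomers) | CCCCCC1CC(=O)CC(=O)C1(Oc1cc(OC)cc2c1C(=O)OC2CCCC)C(=O)OC
F2 | step 6 | 3-butyl-7-[(2,4-dioxo-6-pentylcyclohexyl)oxy]-5-methoxyisobenzofuran-1(3H)-one (mixture of diastereomers) | CCCCCC1CC(=O)CC(=O)C1Oc1cc(OC)cc2c1C(=O)OC2CCCC
F3 | step 9 | methyl 2-[2,4-bis(methoxymethoxy)-6-pentylphenoxy]-6-(1-hydroxypentyl)-4-methoxybenzoate (racemic) | CCCCCc1cc(OCOC)cc(OCOC)c1Oc1cc(OC)cc(C(O)CCCC)c1C(=O)OC
F4 | step 9 | methyl 2-[2,4-bis(methoxymethoxy)-6-pentylphenoxy]-4-methoxy-6-pentanoylbenzoate | CCCCCc1cc(OCOC)cc(OCOC)c1Oc1cc(OC)cc(C(=O)CCCC)c1C(=O)OC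
F0 | step 5 | none | none
F5 | step 10 | 7-[2,4-bis(benzyloxy)-6-pentylphenoxy]-3-butyl-5-methoxyisobenzofuran-1(3H)-one (racemic) | CCCCCc1cc(OCc2ccccc2)cc(OCc2ccccc2)c1Oc1cc(OC)cc2c1C(=O)OC2CCCC
F6 | step 10 | 2-[2,4-bis(benzyloxy)-6-pentylphenoxy]-4-methoxy-6-pentanoylbenzoic acid | CCCCCc1cc(OCc2ccccc2)cc(OCc2ccccc2)c1Oc1cc(OC)cc(C(=O)CCCC)c1C(=O)O
A1 | alternative 1 | methyl 2-[2,4-bis(benzyloxy)-6-pentylphenoxy]-4-(tert-butyldimethylsilyloxy)-6-[1-(tert-butyldimethylsilyloxy)pentyl]benzoate (racemic) | COC(=O)c1c(Oc2c(CCCCC)cc(OCc3ccccc3)cc2OCc2ccccc2)cc(O[Si](C)(C)C(C)(C)C)cc1C(CCCC)O[Si](C)(C)C(C)(C)C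
A2 | alternative 1 | 2,4-bis(benzyloxy)-6-pentylphenol | CCCCCc1cc(OCc2ccccc2)cc(OCc2ccccc2)c1O
A3 | alternative 1 | 1-[2,4-bis(benzyloxy)-6-pentylphenoxy]-3-(tert-butyldimethylsilyloxy)cyclohexa-1,3-diene | CCCCCc1cc(OCc2ccccc2)cc(OCc2ccccc2)c1OC1=CC(O[Si](C)(C)C(C)(C)C)=CCC1
A4 | alternative 1 | methyl 4-(tert-butyldimethylsilyloxy)oct-2-ynoate (racemic) | CCCCC(O[Si](C)(C)C(C)(C)C)C#CC(=O)OC
A5 | alternative 2 | 7-[2,4-bis(benzyloxy)-6-pentylphenoxy]-3-butyl-5-methoxyisobenzofuran-1(3H)-one (racemic) | CCCCC1OC(=O)c2c(Oc3c(CCCCC)cc(OCc4ccccc4)cc3OCc3ccccc3)cc(OC)cc21
A6 | alternative 2 | hept-1-yn-3-yl 3-[2,4-bis(benzyloxy)-6-pentylphenoxy]prop-2-ynoate (racemic) | CCCCC(C#C)OC(=O)C#COc1c(CCCCC)cc(OCc2ccccc2)cc1OCc1ccccc1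
A7 | alternative 2 | methoxyacetylene | COC#C
A8 | alternative 3 | tert-butyl (E)-3-{2-[2,4-bis(benzyloxy)-6-pentylphenoxy]-4-methoxy-6-pentanoylphenyl}acrylate | CCCCC(=O)c1cc(OC)cc(Oc2c(CCCCC)cc(OCc3ccccc3)cc2OCc2ccccc2)c1/C=C/C(=O)OC(C)(C)C
A9 | alternative 3 | 1,5-bis(benzyloxy)-2-(2-iodo-5-methoxyphenoxy)-3-pentylbenzene | CCCCCc1cc(OCc2ccccc2)cc(OCc2ccccc2)c1Oc1cc(OC)ccc1I
A10 | alternative 3 | pentanoic anhydride | CCCCC(=O)OC(=O)CCCC
A11 | alternative 3 | tert-butyl acrylate | C=CC(=O)OC(C)(C)C
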